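## Retrosynthetic overview

1. Target ⇐ removal of the C15 silyl ether; the 3(2H)-furanone is closed last, by gold-catalysed 5-endo attack of the C10 hydroxyl on a macrocyclic C1 ynone.
2. Ten-membered carbocycle ⇐ intramolecular Cr/Ni-mediated addition of a C2 iodoalkyne to a C1 aldehyde (C1–C2 bond), after Mitsunobu inversion and methacrylation at C8.
3. Key union, C7–C8: zinc Barbier allylation of a C8 aldehyde (C8–C10 plus C1) with a 3-(bromomethyl)butenolide (C2–C7, C11–C13, C15). It creates the α-methylene lactone and sets C7 and C8.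
4. The aldehyde comes from (R)-lactic acid (Seebach alkylation sets C10). The bromobutenolide comes from propargyl alcohol, acrolein, trimethylsilylacetylene and 2-(bromomethyl)acrylic acid (lipase resolution sets C6, hydroalumination–iodination sets the alkene, metathesis closes the butenolide).
5. Ring order: butenolide (becomes the lactone) → ten-membered carbocycle → furanone.

Assumption: the SMILES is taken literally, i.e. 6R,7R,8R,10S with C3 and C6 cis across C4=C5 (4Z).

Convention: C1–C15 in names of advanced intermediates are the germacrane locants of the target (C1 ketone, C2=C3 furanone alkene, C4=C5 with C15 on C4, C6 lactone O–CH, C7, C8 ester O–CH, C9 CH2, C10 quaternary C–O, C11=C13 methylidene, C12 lactone C=O, C14 methyl). TBDPS = tert-butyl(diphenyl)silyl, TES = triethylsilyl, TMS = trimethylsilyl, PMB = 4-methoxybenzyl.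

## Route

### Fragment A (aldehyde, C8–C10 and C1)

Step 1
Reactants: 1 (R)-lactic acid
Product: 2 (2R,5R)-2-tert-butyl-5-methyl-1,3-dioxolan-4-one (cis)
Conditions: pivalaldehyde (1.5 equiv), TsOH·H2O (cat.), H2SO4 (cat.), pentane, reflux, Dean–Stark; recrystallise from pentane at −78 °C
Reagents that add atoms: pivalaldehyde, CC(C)(C)C=O
Why: Acid-catalysed acetalisation (Seebach self-regeneration of stereocentres) gives mainly the cis-dioxolanone, obtained pure by crystallisation, so the lactate stereocentre is stored in the new acetal carbon (2R).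

Step 2
Reactants: 2 (2R,5R)-2-tert-butyl-5-methyl-1,3-dioxolan-4-one; 3 allyl bromide
Product: 5 (2R,5S)-2-tert-butyl-5-methyl-5-(prop-2-en-1-yl)-1,3-dioxolan-4-one, via lithium enolate 4 (not isolated)
Conditions: LiN(iPr)2 (LDA, 1.1 equiv), THF, −78 °C; then 3 (1.5 equiv), −78 → −30 °C
Reagents that add atoms: none
Why: Enolate alkylation occurs on the face anti to the tert-butyl group, so allyl replaces H with retention and the C10 quaternary centre is set (d.r. ≥ 95:5 expected).

Step 3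
Reactants: 5 (2R,5S)-2-tert-butyl-5-methyl-5-(prop-2-en-1-yl)-1,3-dioxolan-4-one
Product: 6 (2S)-2-methylpent-4-ene-1,2-diol
Conditions: LiAlH4 (1.5 equiv), Et2O, 0 °C → rt; Fieser work-up (H2O, 15% aq. NaOH)
Reagents that add atoms: none
Why: Hydride reduction of the acetal-lactone releases the diol and reduces the liberated pivalaldehyde, without touching the quaternary centre.

Step 4
Reactants: 6 (2S)-2-methylpent-4-ene-1,2-diol
Product: 7 (2S)-1-[(4-methoxyphenyl)methoxy]-2-methylpent-4-en-2-ol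
Conditions: NaH (1.05 equiv), THF/DMF, 0 °C; 4-methoxybenzyl chloride (1.05 equiv), Bu4NI (cat.), 0 °C → rt
Reagents that add atoms: 4-methoxybenzyl chloride, COc1ccc(CCl)cc1
Why: Williamson etherification is selective for the primary alkoxide over the hindered tertiary one.

Step 5
Reactants: 7 (2S)-1-[(4-methoxyphenyl)methoxy]-2-methylpent-4-en-2-ol
Product: 8 triethyl{[(2S)-1-[(4-methoxyphenyl)methoxy]-2-methylpent-4-en-2-yl]oxy}silane
Conditions: triethylsilyl triflate (1.3 equiv), 2,6-lutidine (2 equiv), CH2Cl2, −78 → 0 °C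
Reagents that add atoms: triethylsilyl trifluoromethanesulfonate, CC[Si](CC)(CC)OS(=O)(=O)C(F)(F)F
Why: Silyl triflate with lutidine is the standard silylation of a tertiary alcohol and affects no stereocentre.

Step 6
Reactants: 8 triethyl{[(2S)-1-[(4-methoxyphenyl)methoxy]-2-methylpent-4-en-2-yl]oxy}silane
Product: 10 (3S)-4-[(4-methoxyphenyl)methoxy]-3-methyl-3-[(triethylsilyl)oxy]butanal, via diol 9 (not isolated)
Conditions: OsO4 (2 mol %), NaIO4 (4 equiv), 2,6-lutidine (2 equiv), dioxane/H2O (3:1), rt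
Reagents that add atoms: osmium tetroxide, O=[Os](=O)(=O)=O (supplies the carbonyl oxygen; turned over by sodium periodate, [Na+].[O-]I(=O)(=O)=O)
Why: Lemieux–Johnson oxidation (dihydroxylation, then periodate glycol cleavage) gives the aldehyde and spares the PMB ether, which ozone could attack.

### Fragment B (bromobutenolide, C2–C7, C11–C13, C15)

Step 7
Reactants: 11 propargyl alcohol
Product: 12 tert-butyl(diphenyl)(prop-2-yn-1-yloxy)silane
Conditions: tert-butyl(chloro)diphenylsilane (1.05 equiv), imidazole (2 equiv), CH2Cl2, 0 °C → rt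
Reagents that add atoms: tert-butyl(chloro)diphenylsilane, CC(C)(C)[Si](Cl)(c1ccccc1)c1ccccc1
Why: Imidazole-promoted silylation protects the future C15 hydroxyl with a group that survives every later step except fluoride.

Step 8
Reactants: 12 tert-butyl(diphenyl)(prop-2-yn-1-yloxy)silane; 13 acrolein
Product: 15 rac-6-{[tert-butyl(diphenyl)silyl]oxy}hex-1-en-4-yn-3-ol, via lithium acetylide 14 (not isolated)
Conditions: n-BuLi (1.05 equiv), THF, −78 °C; then 13 (1.2 equiv), −78 °C; H2O
Reagents that add atoms: none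
Why: Lithium acetylides add 1,2 to acrolein at low temperature, giving the racemic enynol (C6 is resolved in the next step).

Step 9
Reactants: 15 rac-6-{[tert-butyl(diphenyl)silyl]oxy}hex-1-en-4-yn-3-ol
Product: 16 (3S)-6-{[tert-butyl(diphenyl)silyl]oxy}hex-1-en-4-yn-3-ol
Conditions: Amano lipase PS (Burkholderia cepacia lipase), vinyl acetate (3 equiv), hexane, 30 °C, to 52–55% conversion; chromatography
Reagents that add atoms: none
Why: In this lipase kinetic resolution by transesterification the enzyme should acetylate the (R)-enantiomer (large alkynyl, medium vinyl; Kazlauskas rule), leaving the (S)-alcohol that carries the C6 configuration of the target.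

Step 10
Reactants: 16 (3S)-6-{[tert-butyl(diphenyl)silyl]oxy}hex-1-en-4-yn-3-ol
Product: 18 (3S,4Z)-6-{[tert-butyl(diphenyl)silyl]oxy}-5-iodohexa-1,4-dien-3-ol, via cyclic vinylalanate 17 (not isolated)
Conditions: NaAlH2(OCH2CH2OMe)2 (1.6 equiv), THF, 0 °C → rt; EtOAc, −78 °C; then iodine (2 equiv), THF, −78 → 0 °C
Reagents that add atoms: iodine, [I][I]
Why: Hydroxyl-directed trans-hydroalumination puts aluminium on the distal alkyne carbon in a five-membered alanate, and iodinolysis with retention gives the (Z)-3-iodoallylic alcohol, fixing the C4=C5 geometry.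

Step 11
Reactants: 18 (3S,4Z)-6-{[tert-butyl(diphenyl)silyl]oxy}-5-iodohexa-1,4-dien-3-ol; 19 ethynyl(trimethyl)silane
Product: 20 (3S,4E)-5-({[tert-butyl(diphenyl)silyl]oxy}methyl)-7-(trimethylsilyl)hepta-1,4-dien-6-yn-3-ol
Conditions: 19 (1.5 equiv), Pd(PPh3)2Cl2 (3 mol %), CuI (6 mol %), Et3N (3 equiv), THF, rt
Reagents that add atoms: none
Why: Sonogashira coupling of the vinyl iodide (zerovalent palladium with CuI) retains the alkene geometry; Z becomes E only through CIP priorities.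

Step 12
Reactants: 20 (3S,4E)-5-({[tert-butyl(diphenyl)silyl]oxy}methyl)-7-(trimethylsilyl)hepta-1,4-dien-6-yn-3-ol; 21 2-(bromomethyl)prop-2-enoic acid
Product: 22 (3S,4E)-5-({[tert-butyl(diphenyl)silyl]oxy}methyl)-7-(trimethylsilyl)hepta-1,4-dien-6-yn-3-yl 2-(bromomethyl)prop-2-enoate
Conditions: 21 (1.3 equiv), DCC (1.3 equiv), DMAP (5 mol %), CH2Cl2, −20 → 0 °C
Reagents that add atoms: none
Why: Carbodiimide (Steglich) esterification at low temperature acylates the secondary alcohol without displacing the allylic bromide and does not involve the C6 stereocentre.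

Step 13
Reactants: 22 (3S,4E)-5-({[tert-butyl(diphenyl)silyl]oxy}methyl)-7-(trimethylsilyl)hepta-1,4-dien-6-yn-3-yl 2-(bromomethyl)prop-2-enoate
Product: 23 (5R)-3-(bromomethyl)-5-[(1E)-2-({[tert-butyl(diphenyl)silyl]oxy}methyl)-4-(trimethylsilyl)but-1-en-3-yn-1-yl]furan-2(5H)-one
Conditions: second-generation Hoveyda–Grubbs catalyst, (H2IMes)Cl2Ru=CH(C6H4-2-OiPr) (5 mol %), CH2Cl2 (5 mM), 40 °C
Reagents that add atoms: none
Why: Ring-closing metathesis between the terminal vinyl group and the acrylate alkene forms the five-membered butenolide with loss of ethene, the hindered silyl enyne being inert and the phosphine-free catalyst not being quaternised by the allylic bromide.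

### Union, ring closure and end game

Step 14
Reactants: 10 (3S)-4-[(4-methoxyphenyl)methoxy]-3-methyl-3-[(triethylsilyl)oxy]butanal; 23 (5R)-3-(bromomethyl)-5-[(1E)-2-({[tert-butyl(diphenyl)silyl]oxy}methyl)-4-(trimethylsilyl)but-1-en-3-yn-1-yl]furan-2(5H)-one
Product: 25 (4R,5R)-5-[(1E)-2-({[tert-butyl(diphenyl)silyl]oxy}methyl)-4-(trimethylsilyl)but-1-en-3-yn-1-yl]-4-{(1S,3S)-1-hydroxy-4-[(4-methoxyphenyl)methoxy]-3-methyl-3-[(triethylsilyl)oxy]butyl}-3-methylideneoxolan-2-one (6R;7R;8S;10S), via allylzinc bromide 24 (not isolated)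
Conditions: Zn dust (activated, 3 equiv), 10 (1.3 equiv), THF/sat. aq. NH4Cl (3:1), 0 °C → rt
Reagents that add atoms: none
Why: In this zinc Barbier carbonyl allylation the allylzinc attacks the aldehyde through its γ-carbon (C7) anti to the C6 substituent (C6/C7 trans), and a closed chair transition state with the aldehyde chain equatorial should give the 7,8-anti alcohol (8S), the α-methylene lactone being formed in the same event.

Step 15
Reactants: 25 Barbier adduct (6R;7R;8S;10S); 26 methacrylic acid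
Product: 27 (1R,3S)-1-{(2R,3R)-2-[(1E)-2-({[tert-butyl(diphenyl)silyl]oxy}methyl)-4-(trimethylsilyl)but-1-en-3-yn-1-yl]-4-methylidene-5-oxooxolan-3-yl}-4-[(4-methoxyphenyl)methoxy]-3-methyl-3-[(triethylsilyl)oxy]butyl 2-methylprop-2-enoate (6R;7R;8R;10S)
Conditions: 26 (3 equiv), PPh3 (2.5 equiv), diisopropyl azodicarboxylate (2.5 equiv), toluene, 0 °C → rt
Reagents that add atoms: none
Why: Mitsunobu esterification displaces the activated C8 oxygen by methacrylate with clean SN2 inversion, giving the 8R ester of the target in one step.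

Step 16
Reactants: 27 methacrylate (6R;7R;8R;10S)
Product: 28 primary alcohol: 27 with the C1 PMB ether replaced by OH
Conditions: DDQ (1.5 equiv), CH2Cl2/pH 7 phosphate buffer (10:1), 0 °C → rt
Reagents that add atoms: none
Why: Oxidative PMB cleavage by DDQ frees only the C1 hydroxyl, since silyl ethers, acrylates and the silyl alkyne are inert to it.

Step 17
Reactants: 28 primary alcohol
Product: 29 iodoalkyne: 28 with the alkynyl TMS group replaced by iodine
Conditions: N-iodosuccinimide (1.3 equiv), AgNO3 (10 mol %), DMF, rt, dark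
Reagents that add atoms: N-iodosuccinimide, O=C1CCC(=O)N1I
Why: Silver-catalysed iododesilylation converts the alkynylsilane through a silver acetylide into the 1-iodoalkyne under neutral conditions.

Step 18
Reactants: 29 iodoalkyne alcohol
Product: 30 aldehyde: (1R,3S)-1-{(2R,3R)-2-[(1E)-2-({[tert-butyl(diphenyl)silyl]oxy}methyl)-4-iodobut-1-en-3-yn-1-yl]-4-methylidene-5-oxooxolan-3-yl}-3-methyl-4-oxo-3-[(triethylsilyl)oxy]butyl 2-methylprop-2-enoate
Conditions: Dess–Martin periodinane (1.5 equiv), NaHCO3, CH2Cl2, 0 °C → rt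
Reagents that add atoms: none
Why: Dess–Martin oxidation gives the C1 aldehyde under buffered neutral conditions, and C10 cannot epimerise because it bears no hydrogen.

Step 19
Reactants: 30 iodoalkyne aldehyde
Product: 32 macrocyclic propargylic alcohol: (6R,7R,8R,10S)-15-{[tert-butyl(diphenyl)silyl]oxy}-1-hydroxy-8-(2-methylprop-2-enoyloxy)-10-[(triethylsilyl)oxy]germacra-4,11(13)-dien-2-yn-12,6-olide (C3 and C6 cis across C4=C5; both C1 epimers), via alkynylchromium dichloride 31 (not isolated)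
Conditions: CrCl2 (10 equiv), NiCl2 (10 mol %), degassed THF, rt; 30 added by syringe pump over 10 h (final 2 mM)
Reagents that add atoms: none
Why: In this intramolecular Nozaki–Hiyama–Kishi reaction the alkynylchromium species adds only to the aldehyde under neutral conditions that both acrylates tolerate, high dilution favours the ten-membered ring, and the new C1 carbinol is oxidised next so its configuration does not matter.

Step 20
Reactants: 32 macrocyclic propargylic alcohol
Product: 33 macrocyclic ynone: (6R,7R,8R,10S)-15-{[tert-butyl(diphenyl)silyl]oxy}-8-(2-methylprop-2-enoyloxy)-1-oxo-10-[(triethylsilyl)oxy]germacra-4,11(13)-dien-2-yn-12,6-olide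
Conditions: Dess–Martin periodinane (1.5 equiv), NaHCO3, CH2Cl2, 0 °C
Reagents that add atoms: none
Why: Dess–Martin oxidation of the propargylic alcohol gives the ynone and removes the C1 stereocentre, while the silylated C10 oxygen prevents glycol cleavage.

Step 21
Reactants: 33 macrocyclic ynone
Product: 34 hydroxy ynone: (6R,7R,8R,10S)-15-{[tert-butyl(diphenyl)silyl]oxy}-10-hydroxy-8-(2-methylprop-2-enoyloxy)-1-oxogermacra-4,11(13)-dien-2-yn-12,6-olide
Conditions: HF·pyridine, pyridine, THF, 0 °C, 1–2 h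
Reagents that add atoms: none
Why: Buffered fluoride desilylation cleaves the triethylsilyl ether much faster than the primary TBDPS ether.

Step 22
Reactants: 34 hydroxy ynone
Product: 35 (6R,7R,8R,10S,4Z)-15-{[tert-butyl(diphenyl)silyl]oxy}-8-(2-methylprop-2-enoyloxy)-1-oxo-3,10-epoxygermacra-2,4,11(13)-trien-12,6-olide
Conditions: (4-CF3C6H4)3PAuCl (5 mol %), AgO3SCF3 (5 mol %), toluene, rt
Reagents that add atoms: none
Why: Cationic monovalent gold activates the ynone for 5-endo-dig attack of the C10 hydroxyl at C3 (cycloisomerisation to the 3(2H)-furanone), the C15 oxygen being kept silylated so that it cannot compete.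

Step 23
Reactants: 35 silyl ether of the target
Product: 36 target, [(2Z,4R,8R,9R,11S)-2-(hydroxymethyl)-11-methyl-7-methylidene-6,12-dioxo-5,14-dioxatricyclo[9.2.1.0(4,8)]tetradeca-1(13),2-dien-9-yl] 2-methylprop-2-enoate
Conditions: HF·pyridine (excess), THF, 0 °C → rt, 12–24 h
Reagents that add atoms: none
Why: Fluoride desilylation under mildly acidic conditions spares the three Michael acceptors and releases the C15 alcohol.

## Compound list

1 | (R)-lactic acid | C[C@@H](O)C(=O)O | starting material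
2 | (2R,5R)-2-tert-butyl-5-methyl-1,3-dioxolan-4-one (cis) | C[C@H]1O[C@@H](C(C)(C)C)OC1=O | intermediate
3 | allyl bromide | C=CCBr | starting material
4 | lithium enolate of 2 (2R; not isolated) | CC1=C(O[Li])O[C@H](C(C)(C)C)O1 | intermediate
5 | (2R,5S)-2-tert-butyl-5-methyl-5-(prop-2-en-1-yl)-1,3-dioxolan-4-one | C[C@@]1(CC=C)O[C@@H](C(C)(C)C)OC1=O | intermediate
6 | (2S)-2-methylpent-4-ene-1,2-diol | C[C@@](CO)(CC=C)O | intermediate
7 | (2S)-1-[(4-methoxyphenyl)methoxy]-2-methylpent-4-en-2-ol | C[C@@](COCc1ccc(OC)cc1)(CC=C)O | intermediate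
8 | triethyl{[(2S)-1-[(4-methoxyphenyl)methoxy]-2-methylpent-4-en-2-yl]oxy}silane | C[C@@](COCc1ccc(OC)cc1)(CC=C)O[Si](CC)(CC)CC | intermediate
9 | (4S)-5-[(4-methoxyphenyl)methoxy]-4-methyl-4-[(triethylsilyl)oxy]pentane-1,2-diol (C2 epimers; not isolated) | C[C@@](COCc1ccc(OC)cc1)(CC(O)CO)O[Si](CC)(CC)CC | intermediate
10 | (3S)-4-[(4-methoxyphenyl)methoxy]-3-methyl-3-[(triethylsilyl)oxy]butanal | C[C@@](COCc1ccc(OC)cc1)(CC=O)O[Si](CC)(CC)CC | intermediate
11 | propargyl alcohol | C#CCO | starting material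
12 | tert-butyl(diphenyl)(prop-2-yn-1-yloxy)silane | C#CCO[Si](c1ccccc1)(c1ccccc1)C(C)(C)C | intermediate
13 | acrolein | C=CC=O | starting material
14 | lithium acetylide of 12 (not isolated) | [Li]C#CCO[Si](c1ccccc1)(c1ccccc1)C(C)(C)C | intermediate
15 | rac-6-{[tert-butyl(diphenyl)silyl]oxy}hex-1-en-4-yn-3-ol | C=CC(O)C#CCO[Si](c1ccccc1)(c1ccccc1)C(C)(C)C | intermediate
16 | (3S)-6-{[tert-butyl(diphenyl)silyl]oxy}hex-1-en-4-yn-3-ol | C=C[C@H](O)C#CCO[Si](c1ccccc1)(c1ccccc1)C(C)(C)C | intermediate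
17 | sodium cyclic vinylalanate from 16 (O on C6, Al on C4, two 2-methoxyethoxy ligands; not isolated) | [Na+].C=C[C@@H]1O[Al-](OCCOC)(OCCOC)C(CO[Si](c2ccccc2)(c2ccccc2)C(C)(C)C)=C1 | intermediate
18 | (3S,4Z)-6-{[tert-butyl(diphenyl)silyl]oxy}-5-iodohexa-1,4-dien-3-ol | C=C[C@H](O)/C=C(\I)CO[Si](c1ccccc1)(c1ccccc1)C(C)(C)C | intermediate
19 | ethynyl(trimethyl)silane | C#C[Si](C)(C)C | starting material
20 | (3S,4E)-5-({[tert-butyl(diphenyl)silyl]oxy}methyl)-7-(trimethylsilyl)hepta-1,4-dien-6-yn-3-ol | C=C[C@H](O)/C=C(\C#C[Si](C)(C)C)CO[Si](c1ccccc1)(c1ccccc1)C(C)(C)C | intermediate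
21 | 2-(bromomethyl)prop-2-enoic acid | C=C(CBr)C(=O)O | starting material
22 | (3S,4E)-5-({[tert-butyl(diphenyl)silyl]oxy}methyl)-7-(trimethylsilyl)hepta-1,4-dien-6-yn-3-yl 2-(bromomethyl)prop-2-enoate | C=C[C@H](OC(=O)C(=C)CBr)/C=C(\C#C[Si](C)(C)C)CO[Si](c1ccccc1)(c1ccccc1)C(C)(C)C | intermediate
23 | (5R)-3-(bromomethyl)-5-[(1E)-2-({[tert-butyl(diphenyl)silyl]oxy}methyl)-4-(trimethylsilyl)but-1-en-3-yn-1-yl]furan-2(5H)-one | BrCC1=C[C@H](OC1=O)/C=C(\C#C[Si](C)(C)C)CO[Si](c2ccccc2)(c2ccccc2)C(C)(C)C | intermediate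
24 | allylzinc bromide from 23 (Zn on the former CH2Br carbon; not isolated) | Br[Zn]CC1=C[C@H](OC1=O)/C=C(\C#C[Si](C)(C)C)CO[Si](c2ccccc2)(c2ccccc2)C(C)(C)C | intermediate
25 | Barbier adduct, (4R,5R)-5-[(1E)-2-({[tert-butyl(diphenyl)silyl]oxy}methyl)-4-(trimethylsilyl)but-1-en-3-yn-1-yl]-4-{(1S,3S)-1-hydroxy-4-[(4-methoxyphenyl)methoxy]-3-methyl-3-[(triethylsilyl)oxy]butyl}-3-methylideneoxolan-2-one (6R,7R,8S,10S) | C=C1C(=O)O[C@H](/C=C(\C#C[Si](C)(C)C)CO[Si](c2ccccc2)(c2ccccc2)C(C)(C)C)[C@H]1[C@@H](O)C[C@](C)(O[Si](CC)(CC)CC)COCc1ccc(OC)cc1 | intermediate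
26 | methacrylic acid | C=C(C)C(=O)O | starting material
27 | (1R,3S)-1-{(2R,3R)-2-[(1E)-2-({[tert-butyl(diphenyl)silyl]oxy}methyl)-4-(trimethylsilyl)but-1-en-3-yn-1-yl]-4-methylidene-5-oxooxolan-3-yl}-4-[(4-methoxyphenyl)methoxy]-3-methyl-3-[(triethylsilyl)oxy]butyl 2-methylprop-2-enoate (6R,7R,8R,10S) | C=C1C(=O)O[C@H](/C=C(\C#C[Si](C)(C)C)CO[Si](c2ccccc2)(c2ccccc2)C(C)(C)C)[C@H]1[C@H](OC(=O)C(C)=C)C[C@](C)(O[Si](CC)(CC)CC)COCc1ccc(OC)cc1 | intermediate
28 | primary alcohol, 27 with 4-hydroxy in place of the PMB ether (6R,7R,8R,10S) | C=C1C(=O)O[C@H](/C=C(\C#C[Si](C)(C)C)CO[Si](c2ccccc2)(c2ccccc2)C(C)(C)C)[C@H]1[C@H](OC(=O)C(C)=C)C[C@](C)(O[Si](CC)(CC)CC)CO | intermediate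
29 | iodoalkyne alcohol, 28 with a 4-iodobut-1-en-3-yn-1-yl terminus in place of the TMS alkyne | C=C1C(=O)O[C@H](/C=C(\C#CI)CO[Si](c2ccccc2)(c2ccccc2)C(C)(C)C)[C@H]1[C@H](OC(=O)C(C)=C)C[C@](C)(O[Si](CC)(CC)CC)CO | intermediate
30 | (1R,3S)-1-{(2R,3R)-2-[(1E)-2-({[tert-butyl(diphenyl)silyl]oxy}methyl)-4-iodobut-1-en-3-yn-1-yl]-4-methylidene-5-oxooxolan-3-yl}-3-methyl-4-oxo-3-[(triethylsilyl)oxy]butyl 2-methylprop-2-enoate | C=C1C(=O)O[C@H](/C=C(\C#CI)CO[Si](c2ccccc2)(c2ccccc2)C(C)(C)C)[C@H]1[C@H](OC(=O)C(C)=C)C[C@](C)(O[Si](CC)(CC)CC)C=O | intermediate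
31 | alkynylchromium dichloride from 30 (Cr in place of I; not isolated) | C=C1C(=O)O[C@H](/C=C(\C#C[Cr](Cl)Cl)CO[Si](c2ccccc2)(c2ccccc2)C(C)(C)C)[C@H]1[C@H](OC(=O)C(C)=C)C[C@](C)(O[Si](CC)(CC)CC)C=O | intermediate
32 | (6R,7R,8R,10S)-15-{[tert-butyl(diphenyl)silyl]oxy}-1-hydroxy-8-(2-methylprop-2-enoyloxy)-10-[(triethylsilyl)oxy]germacra-4,11(13)-dien-2-yn-12,6-olide (C3/C6 cis across C4=C5; C1 epimers) | C=C(C)C(=O)O[C@@H]1C[C@](C)(O[Si](CC)(CC)CC)C(O)C#C/C(CO[Si](c3ccccc3)(c3ccccc3)C(C)(C)C)=C\[C@H]2OC(=O)C(=C)[C@@H]21 | intermediate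
33 | (6R,7R,8R,10S)-15-{[tert-butyl(diphenyl)silyl]oxy}-8-(2-methylprop-2-enoyloxy)-1-oxo-10-[(triethylsilyl)oxy]germacra-4,11(13)-dien-2-yn-12,6-olide | C=C(C)C(=O)O[C@@H]1C[C@](C)(O[Si](CC)(CC)CC)C(=O)C#C/C(CO[Si](c3ccccc3)(c3ccccc3)C(C)(C)C)=C\[C@H]2OC(=O)C(=C)[C@@H]21 | intermediate
34 | (6R,7R,8R,10S)-15-{[tert-butyl(diphenyl)silyl]oxy}-10-hydroxy-8-(2-methylprop-2-enoyloxy)-1-oxogermacra-4,11(13)-dien-2-yn-12,6-olide | C=C(C)C(=O)O[C@@H]1C[C@](C)(O)C(=O)C#C/C(CO[Si](c3ccccc3)(c3ccccc3)C(C)(C)C)=C\[C@H]2OC(=O)C(=C)[C@@H]21 | intermediate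
35 | (6R,7R,8R,10S,4Z)-15-{[tert-butyl(diphenyl)silyl]oxy}-8-(2-methylprop-2-enoyloxy)-1-oxo-3,10-epoxygermacra-2,4,11(13)-trien-12,6-olide | C=C(C)C(=O)O[C@@H]1C[C@]2(C)OC(=CC2=O)/C(CO[Si](c3ccccc3)(c3ccccc3)C(C)(C)C)=C\[C@H]2OC(=O)C(=C)[C@@H]21 | intermediate
36 | CNP0180483.4, [(2Z,4R,8R,9R,11S)-2-(hydroxymethyl)-11-methyl-7-methylidene-6,12-dioxo-5,14-dioxatricyclo[9.2.1.0(4,8)]tetradeca-1(13),2-dien-9-yl] 2-methylprop-2-enoate | C=C(C)C(=O)O[C@@H]1C[C@]2(C)OC(=CC2=O)/C(CO)=C\[C@H]2OC(=O)C(=C)[C@@H]21 | target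

## Step count and risks

Total: 23 steps. Longest linear sequence: 17 steps (steps 7–13, then 14–23, from propargyl alcohol); the lactic acid branch is 6 steps before the union.

The three steps most likely to fail:

**Step 19 (ring closure).** A strained ten-membered enyne is formed next to two Michael acceptors; oligomerisation or reduction of the iodoalkyne could win. The fallback closes the ring one bond further on, at C3–C4, by intramolecular Sonogashira coupling, which means carrying the vinyl iodide instead of the enyne. It sets out from 18 and comes back at 32. Compound 18 is esterified with 21 (DCC, DMAP cat.) to the iodo ester F1, and ring-closing metathesis gives the iodo bromobutenolide F2. Zinc Barbier coupling with 10 gives the iodo adduct F3, Mitsunobu reaction with 26 gives the iodo methacrylate F4, DDQ gives the primary alcohol F5, and Dess–Martin oxidation gives the aldehyde F6. Addition of HC≡CMgBr (THF, −78 °C) gives the terminal propargylic alcohol F7. Slow addition of F7 to Pd(PPh3)4 (20 mol %), CuI (10 mol %) and iPr2NEt in degassed THF (1 mM) then closes the ring to 32.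

**Step 15 (Mitsunobu inversion).** C8 lies between a ring methine and a neopentyl-type CH2, so elimination or a sluggish displacement is possible; the step also depends on 25 having the predicted 8S configuration, which should be confirmed (Mosher esters). The fallback resets C8 by oxidation and reagent-controlled reduction. It sets out from 25 and comes back at 27. Dess–Martin oxidation of 25 gives the C8 ketone F8. Reduction with (S)-2-methyl-CBS-oxazaborolidine and catecholborane (toluene, −78 °C), which treats the α-branched C7 side as the large group, gives the (8R)-alcohol F9. Acylation of F9 with methacrylic anhydride (Et3N, DMAP, CH2Cl2, 0 °C) gives 27. The same acylation would be used directly if the Barbier reaction turned out to give the 8R alcohol.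

**Step 9 (enzymatic resolution).** The enantioselectivity of the lipase for this particular vinyl/alkynyl carbinol is unverified, and the yield is capped at 50%. The fallback replaces the resolution by a catalytic asymmetric carbon–carbon bond formation. It sets out from 12 (with 13) and comes back at 16, skipping 15. Alkyne 12 is treated with Me2Zn (3 equiv), a ProPhenol ligand (10 mol %) and Ph3P=O (20 mol %) in toluene, and acrolein is added at 0 °C. The ligand antipode is the one that gives the (S)-alcohol, checked by chiral HPLC against resolved 16. This detour makes no compound outside the list (none F0).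

## Further compounds

F1 | step 19 | (3S,4Z)-6-{[tert-butyl(diphenyl)silyl]oxy}-5-iodohexa-1,4-dien-3-yl 2-(bromomethyl)prop-2-enoate | C=C[C@H](OC(=O)C(=C)CBr)/C=C(\I)CO[Si](c1ccccc1)(c1ccccc1)C(C)(C)C
F2 | step 19 | (5S)-3-(bromomethyl)-5-[(1Z)-3-{[tert-butyl(diphenyl)silyl]oxy}-2-iodoprop-1-en-1-yl]furan-2(5H)-one (same spatial arrangement as 23) | BrCC1=C[C@H](OC1=O)/C=C(\I)CO[Si](c2ccccc2)(c2ccccc2)C(C)(C)C
F3 | step 19 | iodo Barbier adduct: 25 with iodine on C4 in place of the silyl alkyne | C=C1C(=O)O[C@H](/C=C(\I)CO[Si](c2ccccc2)(c2ccccc2)C(C)(C)C)[C@H]1[C@@H](O)C[C@](C)(O[Si](CC)(CC)CC)COCc1ccc(OC)cc1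
F4 | step 19 | iodo methacrylate: 27 with iodine on C4 in place of the silyl alkyne | C=C1C(=O)O[C@H](/C=C(\I)CO[Si](c2ccccc2)(c2ccccc2)C(C)(C)C)[C@H]1[C@H](OC(=O)C(C)=C)C[C@](C)(O[Si](CC)(CC)CC)COCc1ccc(OC)cc1
F5 | step 19 | iodo primary alcohol: F4 with C1 OH in place of the PMB ether | C=C1C(=O)O[C@H](/C=C(\I)CO[Si](c2ccccc2)(c2ccccc2)C(C)(C)C)[C@H]1[C@H](OC(=O)C(C)=C)C[C@](C)(O[Si](CC)(CC)CC)CO
F6 | step 19 | iodo aldehyde: F5 oxidised at C1 | C=C1C(=O)O[C@H](/C=C(\I)CO[Si](c2ccccc2)(c2ccccc2)C(C)(C)C)[C@H]1[C@H](OC(=O)C(C)=C)C[C@](C)(O[Si](CC)(CC)CC)C=O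
F7 | step 19 | terminal propargylic alcohol: F6 after addition of ethynyl to C1 (C1 epimers) | C=C1C(=O)O[C@H](/C=C(\I)CO[Si](c2ccccc2)(c2ccccc2)C(C)(C)C)[C@H]1[C@H](OC(=O)C(C)=C)C[C@](C)(O[Si](CC)(CC)CC)C(O)C#C
F8 | step 15 | C8 ketone: 25 oxidised at C8 (6R,7S,10S) | C=C1C(=O)O[C@H](/C=C(\C#C[Si](C)(C)C)CO[Si](c2ccccc2)(c2ccccc2)C(C)(C)C)[C@H]1C(=O)C[C@](C)(O[Si](CC)(CC)CC)COCc1ccc(OC)cc1
F9 | step 15 | (8R)-alcohol: C8 epimer of 25 (6R,7R,8R,10S) | C=C1C(=O)O[C@H](/C=C(\C#C[Si](C)(C)C)CO[Si](c2ccccc2)(c2ccccc2)C(C)(C)C)[C@H]1[C@H](O)C[C@](C)(O[Si](CC)(CC)CC)COCc1ccc(OC)cc1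
F0 | step 9 | none | none
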